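**Strategy.** Ring numbering: O1, O2, C3 (CH), C4, C5, C6 (ketal). The 1,2-dioxane is cut at C4–C5 and at O2–C3, leaving a four-atom C5–C6–O1–O2 unit and a two-carbon C3–C4 unit. The key step joins three components in one flask: the kinetic enolate of an enynyl methyl ketone (C5), a malic-acid-derived 1,2-cyclic sulfate (C4 and C3) and hydrogen peroxide (O1–O2). It exploits the 1,4-relationship between ketal carbon C6 and the oxygenated stereocentre C3: enolate alkylation forges C4–C5, then the ketone perhydrate displaces the unmasked secondary sulfate, forging O2–C3 with inversion. The precursors are an acyclic ketone and a small chiral cyclic sulfate.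

Key step: step 6

Remark on the chemistry: C6 is assumed to equilibrate in acidic methanol through the ring peroxycarbenium ion, and the anomer with axial OMe and both carbon chains equatorial (the 3S,6R series) is assumed to be the more stable one. Atom labels C3–C6, O1, O2 in the Why lines are those of the target ring.

Step 1
Reactants: 1 undec-1-yne
Product: 3 (E)-1-iodoundec-1-ene, via alkenylzirconocene chloride 2 (not isolated)
Conditions: Cp2Zr(H)Cl, THF, rt; then I2, 0 °C
Reagents that add atoms: iodine, II
Why: Hydrozirconation (syn addition, zirconium to the terminal carbon) followed by iodinolysis with retention should give the E-alkenyl iodide, which fixes the alkene geometry of the side chain.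

Step 2
Reactants: 3 (E)-1-iodoundec-1-ene; 4 hept-6-yn-2-one
Product: 5 (8E)-octadec-8-en-6-yn-2-one
Conditions: PdCl2(PPh3)2 (cat.), CuI (cat.), Et3N, THF, rt
Reagents that add atoms: none
Why: Sonogashira coupling of an alkenyl iodide proceeds at room temperature with retention of the E geometry and should leave the methyl ketone untouched.

Step 3
Reactants: 6 2-[(4S)-2,2-dimethyl-1,3-dioxolan-4-yl]ethan-1-ol
Product: 7 tert-butyl{2-[(4S)-2,2-dimethyl-1,3-dioxolan-4-yl]ethoxy}dimethylsilane
Conditions: TBSCl, imidazole, DMF, rt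
Reagents that add atoms: tert-butyldimethylsilyl chloride, CC(C)(C)[Si](C)(C)Cl
Why: Routine silyl ether protection of the primary alcohol that later becomes the carboxyl carbon; the stereocentre is not touched.

Step 4
Reactants: 7 tert-butyl{2-[(4S)-2,2-dimethyl-1,3-dioxolan-4-yl]ethoxy}dimethylsilane
Product: 8 (2S)-4-[(tert-butyldimethylsilyl)oxy]butane-1,2-diol
Conditions: CuCl2·2H2O, MeCN, 0 °C
Reagents that add atoms: none
Why: Lewis-acid-mediated hydrolysis of the terminal isopropylidene acetal (acetal deprotection) is expected to be faster than loss of the primary silyl ether, and no bond to the stereocentre is broken.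

Step 5
Reactants: 8 (2S)-4-[(tert-butyldimethylsilyl)oxy]butane-1,2-diol
Product: 10 (4S)-4-{2-[(tert-butyldimethylsilyl)oxy]ethyl}-1,3,2-dioxathiolane 2,2-dioxide, via cyclic sulfite 9 (not isolated)
Conditions: SOCl2, Et3N, CH2Cl2, 0 °C; then RuCl3·xH2O (cat.), NaIO4, MeCN/H2O, 0 °C
Reagents that add atoms: thionyl chloride, O=S(Cl)Cl; sodium periodate, [Na+].[O-]I(=O)(=O)=O
Why: Cyclic sulfite formation and ruthenium-tetroxide-catalysed oxidation (the standard cyclic sulfate synthesis) activate both carbinol carbons without breaking their C–O bonds, so the S configuration is retained.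

Step 6
Reactants: 5 (8E)-octadec-8-en-6-yn-2-one; 10 (4S)-4-{2-[(tert-butyldimethylsilyl)oxy]ethyl}-1,3,2-dioxathiolane 2,2-dioxide
Product: 14 (6S)-6-{2-[(tert-butyldimethylsilyl)oxy]ethyl}-3-[(6E)-hexadec-6-en-4-yn-1-yl]-1,2-dioxan-3-ol, via lithium enolate 11 (not isolated), via lithium alkyl sulfate 12 (not isolated), via ketone perhydrate 13 (not isolated)
Conditions: LDA (LiN(i-Pr)2), THF, −78 °C; then 10, −78 to 0 °C; then 50% aq. H2O2, LiOH·H2O, THF/H2O, 0 to 40 °C
Reagents that add atoms: hydrogen peroxide, OO
Why: Proposed new method: the kinetic enolate 11 opens cyclic sulfate 10 by SN2 at its primary carbon (C4–C5 bond) and thereby unmasks the secondary alkyl sulfate 12; LiOOH then adds reversibly to the ketone, and the peroxy anion of perhydrate 13 displaces sulfate at the secondary carbon (O2–C3 bond). The closest known reaction types are the one-flask double displacement of 1,2-cyclic sulfates by 1,n-dinucleophiles (cyclopropanes from malonates, morpholines from amino alcohols) and the SN2 perhydrolysis of secondary sulfonates by alkaline hydrogen peroxide, but a ketone perhydrate has not been used as the second nucleophile on a sulfate monoester. The 1,2-dioxane closes 6-exo-tet through a chair-like transition state. C3 is set by the substrate: inversion at the (R)-sulfate carbon, whose configuration comes unchanged from 6, gives S, while the hemiketal carbon forms as an equilibrating mixture that step 7 resolves. The step needs methyl-side enolisation (LDA at −78 °C, kinetic control), attack at the primary and not the secondary sulfate carbon (sterics), and peroxide O-alkylation in preference to 3-exo C-alkylation or 5-exo O-alkylation of the keto sulfate; weakly basic LiOOH is meant to secure the last point, because it keeps the enolate concentration negligible while the alpha-effect nucleophile sits 1,4 to the leaving group.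

Step 7
Reactants: 14 (6S)-6-{2-[(tert-butyldimethylsilyl)oxy]ethyl}-3-[(6E)-hexadec-6-en-4-yn-1-yl]-1,2-dioxan-3-ol
Product: 15 2-[(3S,6R)-6-[(6E)-hexadec-6-en-4-yn-1-yl]-6-methoxy-1,2-dioxan-3-yl]ethan-1-ol
Conditions: CSA (cat.), MeOH, rt
Reagents that add atoms: methanol, CO
Why: Acid-catalysed transketalisation through the ring peroxycarbenium ion should put OMe on C6 under thermodynamic control (axial OMe, both carbon chains equatorial, hence 6R), and the same acidic methanol cleaves the primary silyl ether.

Step 8
Reactants: 15 2-[(3S,6R)-6-[(6E)-hexadec-6-en-4-yn-1-yl]-6-methoxy-1,2-dioxan-3-yl]ethan-1-ol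
Product: 16 2-[(3S,6R)-6-[(6E)-hexadec-6-en-4-yn-1-yl]-6-methoxy-1,2-dioxan-3-yl]acetic acid
Conditions: TEMPO (cat.), PhI(OAc)2, MeCN/pH 7 phosphate buffer, rt
Reagents that add atoms: water, O
Why: Nitroxyl-catalysed oxidation (TEMPO/PhI(OAc)2) takes the primary alcohol through the aldehyde hydrate to the acid under near-neutral conditions that the peroxyketal, the enyne and both stereocentres should tolerate.

**Compound list**

1 | undec-1-yne | CCCCCCCCCC#C | starting material
2 | chloro[(E)-undec-1-en-1-yl]zirconocene (not isolated) | CCCCCCCCC/C=C/[Zr](Cl)(C1C=CC=C1)C1C=CC=C1 | intermediate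
3 | (E)-1-iodoundec-1-ene | CCCCCCCCC/C=C/I | intermediate
4 | hept-6-yn-2-one | CC(=O)CCCC#C | starting material
5 | (8E)-octadec-8-en-6-yn-2-one | CCCCCCCCC/C=C/C#CCCCC(C)=O | intermediate
6 | 2-[(4S)-2,2-dimethyl-1,3-dioxolan-4-yl]ethan-1-ol | CC1(C)OC[C@H](CCO)O1 | starting material
7 | tert-butyl{2-[(4S)-2,2-dimethyl-1,3-dioxolan-4-yl]ethoxy}dimethylsilane | CC1(C)OC[C@H](CCO[Si](C)(C)C(C)(C)C)O1 | intermediate
8 | (2S)-4-[(tert-butyldimethylsilyl)oxy]butane-1,2-diol | OC[C@H](CCO[Si](C)(C)C(C)(C)C)O | intermediate
9 | (4S)-4-{2-[(tert-butyldimethylsilyl)oxy]ethyl}-1,3,2-dioxathiolane 2-oxide (not isolated, both sulfur epimers) | O=S1OC[C@H](CCO[Si](C)(C)C(C)(C)C)O1 | intermediate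
10 | (4S)-4-{2-[(tert-butyldimethylsilyl)oxy]ethyl}-1,3,2-dioxathiolane 2,2-dioxide | O=S1(=O)OC[C@H](CCO[Si](C)(C)C(C)(C)C)O1 | intermediate
11 | lithium (8E)-octadeca-1,8-dien-6-yn-2-olate (not isolated) | [Li+].[O-]C(=C)CCCC#C/C=C/CCCCCCCCC | intermediate
12 | lithium (3R,12E)-1-[(tert-butyldimethylsilyl)oxy]-6-oxodocos-12-en-10-yn-3-yl sulfate (not isolated) | CCCCCCCCC/C=C/C#CCCCC(=O)CC[C@H](CCO[Si](C)(C)C(C)(C)C)OS(=O)(=O)[O-].[Li+] | intermediate
13 | lithium (3R,12E)-1-[(tert-butyldimethylsilyl)oxy]-6-hydroperoxy-6-hydroxydocos-12-en-10-yn-3-yl sulfate (not isolated) | CCCCCCCCC/C=C/C#CCCCC(O)(OO)CC[C@H](CCO[Si](C)(C)C(C)(C)C)OS(=O)(=O)[O-].[Li+] | intermediate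
14 | (6S)-6-{2-[(tert-butyldimethylsilyl)oxy]ethyl}-3-[(6E)-hexadec-6-en-4-yn-1-yl]-1,2-dioxan-3-ol (both hemiketal epimers) | CCCCCCCCC/C=C/C#CCCCC1(O)CC[C@@H](CCO[Si](C)(C)C(C)(C)C)OO1 | intermediate
15 | 2-[(3S,6R)-6-[(6E)-hexadec-6-en-4-yn-1-yl]-6-methoxy-1,2-dioxan-3-yl]ethan-1-ol | CCCCCCCCC/C=C/C#CCCC[C@]1(OC)CC[C@@H](CCO)OO1 | intermediate
16 | 2-[(3S,6R)-6-[(6E)-hexadec-6-en-4-yn-1-yl]-6-methoxy-1,2-dioxan-3-yl]acetic acid | CCCCCCCCC/C=C/C#CCCC[C@]1(OC)CC[C@@H](CC(=O)O)OO1 | target

**Totals.** Total step count: 8. Longest linear sequence: 6 steps (steps 3 to 8, from 6 to 16).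

**Steps most likely to fail**

1. Step 6 (bears the label). The anionic secondary sulfate is a sluggish leaving group, so the peroxide displacement may be outrun by 3-exo C-alkylation to a cyclopropyl ketone, by 5-exo O-alkylation through the ketone hydrate, or by plain hydrolysis. The enolate alkylation may also lose its methyl-side regiocontrol through proton exchange. The fallback uses known chemistry and sets out from 5 and 10. The enolate alkylation is run as before, but the alkyl sulfate 12 is hydrolysed under the usual conditions (cat. H2SO4, 1 equiv H2O, THF; S–O cleavage, retention) to the γ-hydroxy ketone F1. Mesylation (MsCl, Et3N, CH2Cl2) gives the keto mesylate F2. Treatment with 50% H2O2 and cat. CSA in MeOH turns the ketone into the methoxy hydroperoxy ketal and removes the silyl group, giving the hydroperoxy ketal mesylate F3. KOtBu with 18-crown-6 in THF then closes the ring by intramolecular SN2 alkylation of the hydroperoxide with inversion. After C6 equilibration under the conditions of step 7, the route is rejoined at 15.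

2. Step 7. Acid may open the peroxyhemiketal to the hydroperoxy ketone and divert it into acyclic ketals or acid-induced peroxide fragmentation, or the anomer equilibrium at C6 may not favour the 6R series enough. The fallback sets out from 14. Purdie-type O-methylation of the hemiketal hydroxyl (MeI, Ag2O, CH2Cl2, dark) never breaks a C6–O bond and should alkylate the major axial-OH anomer with retention, giving the silyl-protected methoxy dioxane F4. Desilylation with TBAF/AcOH in THF rejoins the route at 15.

3. Step 8. The β-peroxy aldehyde formed on the way may undergo base-type elimination with ring opening, or the methyl ketal may hydrolyse in the aqueous oxidising medium. The fallback sets out from 15 and separates the two oxidation stages. Buffered Dess–Martin oxidation (NaHCO3, CH2Cl2) gives the aldehyde F5, which is isolated. Pinnick oxidation (NaClO2, NaH2PO4, 2-methylbut-2-ene, t-BuOH/H2O) then rejoins the route at 16.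

Further compounds
F1 | step 6 | (3R,12E)-1-[(tert-butyldimethylsilyl)oxy]-3-hydroxydocos-12-en-10-yn-6-one | CCCCCCCCC/C=C/C#CCCCC(=O)CC[C@H](CCO[Si](C)(C)C(C)(C)C)O
F2 | step 6 | (3R,12E)-1-[(tert-butyldimethylsilyl)oxy]-6-oxodocos-12-en-10-yn-3-yl methanesulfonate | CCCCCCCCC/C=C/C#CCCCC(=O)CC[C@H](CCO[Si](C)(C)C(C)(C)C)OS(C)(=O)=O
F3 | step 6 | (3R,12E)-6-hydroperoxy-1-hydroxy-6-methoxydocos-12-en-10-yn-3-yl methanesulfonate | CCCCCCCCC/C=C/C#CCCCC(OC)(OO)CC[C@H](CCO)OS(C)(=O)=O
F4 | step 7 | tert-butyl{2-[(3S,6R)-6-[(6E)-hexadec-6-en-4-yn-1-yl]-6-methoxy-1,2-dioxan-3-yl]ethoxy}dimethylsilane | CCCCCCCCC/C=C/C#CCCC[C@]1(OC)CC[C@@H](CCO[Si](C)(C)C(C)(C)C)OO1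
F5 | step 8 | 2-[(3S,6R)-6-[(6E)-hexadec-6-en-4-yn-1-yl]-6-methoxy-1,2-dioxan-3-yl]acetaldehyde | CCCCCCCCC/C=C/C#CCCC[C@]1(OC)CC[C@@H](CC=O)OO1
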